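The 1,4-benzoquinone ring is disconnected at its two carbonyl–CH bonds, C4–C5 and C6–C1 (C2 carries the furan): the unsubstituted C5=C6 edge becomes acetylene and the remaining O=C1–C2(furyl)=C3H–C4=O unit is stored as a strained 3-furylcyclobut-3-ene-1,2-dione. Univalent cobalt opens the acyl–acyl bond of that four-membered ring to a maleoylcobalt metallacycle, and acetylene insertion followed by reductive elimination should close the quinone ring at its final oxidation level, both bonds in one operation and without a regiochemical question because the two-carbon partner is symmetric. The precursor is a cobaltacyclopentenedione carrying the finished furan, the R carbinol ester and the prenyl chain.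

Key step: step 7

Remark: 6, 13 and ClCo(PPh3)3 are taken as purchased reagents (13 is otherwise one step from squaric acid and oxalyl chloride), and 17 is formulated as the octahedral chloro(pyridine)(dimethylglyoxime) maleoyl complex of trivalent cobalt.

Step 1
Reactants: 1 furan-3-carbaldehyde
Product: 5 5-(tributylstannyl)furan-3-carbaldehyde, via lithium morpholino alkoxide 2 (not isolated), via C5-lithiated morpholino alkoxide 3 (not isolated), via stannylated morpholino alkoxide 4 (not isolated)
Conditions: morpholine, n-BuLi, THF, −78 °C; 1; sec-BuLi, −78 °C; Bu3SnCl, −78 °C → rt; H2O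
Reagents that add atoms: tributyltin chloride, CCCC[Sn](Cl)(CCCC)CCCC
Why: In situ protection of the aldehyde as a bulky, non-chelating α-amino alkoxide should shield C2 so that directed lithiation by sec-BuLi takes the remote α-proton at C5, and stannylation followed by hydrolysis of the aminal returns the aldehyde.

Step 2
Reactants: 5 5-(tributylstannyl)furan-3-carbaldehyde; 6 (+)-B-allyldiisopinocampheylborane (the enantiomer made from (−)-α-pinene)
Product: 8 (1R)-1-[5-(tributylstannyl)furan-3-yl]but-3-en-1-ol, via diisopinocampheylborinate ester 7 (not isolated)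
Conditions: (+)-Ipc2B(allyl) (1.2 equiv), Et2O, −78 °C; then HOCH2CH2NH2, rt
Reagents that add atoms: (+)-B-allyldiisopinocampheylborane (6), C=CCB([C@H]1C[C@H]2C[C@@H]([C@@H]1C)C2(C)C)[C@H]1C[C@H]2C[C@@H]([C@@H]1C)C2(C)C
Why: Brown allylboration through a closed chair (Zimmerman–Traxler) transition state, in which the (−)-α-pinene-derived isopinocampheyl groups direct allyl transfer to the Re face of the aldehyde and so set the R carbinol center, with a non-oxidative ethanolamine work-up that spares the C–Sn bond.

Step 3
Reactants: 8 (1R)-1-[5-(tributylstannyl)furan-3-yl]but-3-en-1-ol; 9 3-methylbutanoyl chloride (isovaleryl chloride)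
Product: 10 (1R)-1-[5-(tributylstannyl)furan-3-yl]but-3-en-1-yl 3-methylbutanoate
Conditions: 9 (1.3 equiv), pyridine, DMAP (cat.), CH2Cl2, 0 °C → rt
Reagents that add atoms: 3-methylbutanoyl chloride (9), CC(C)CC(Cl)=O
Why: DMAP-catalysed acylation (nucleophilic acyl substitution) leaves the C–O bond of the stereocenter untouched, so the configuration is retained, and the pyridine buffer keeps HCl away from the acid-labile furylstannane.

Step 4
Reactants: 10 (1R)-1-[5-(tributylstannyl)furan-3-yl]but-3-en-1-yl 3-methylbutanoate; 11 2-methylbut-2-ene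
Product: 12 (1R)-4-methyl-1-[5-(tributylstannyl)furan-3-yl]pent-3-en-1-yl 3-methylbutanoate
Conditions: second-generation Grubbs catalyst RuCl2(=CHPh)(PCy3)(H2IMes) (5 mol %), 2-methylbut-2-ene (excess), CH2Cl2, rt
Reagents that add atoms: 2-methylbut-2-ene (11), CC=C(C)C
Why: Olefin cross-metathesis of the terminal alkene with excess 2-methylbut-2-ene should install the trisubstituted prenyl terminus, driven by loss of propene, while the ester and the aryl C–Sn bond are inert to the ruthenium carbene.

Step 5
Reactants: 12 (1R)-4-methyl-1-[5-(tributylstannyl)furan-3-yl]pent-3-en-1-yl 3-methylbutanoate; 13 3,4-dichlorocyclobut-3-ene-1,2-dione (squaric dichloride)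
Product: 15 (1R)-1-[5-(3,4-dioxocyclobut-1-en-1-yl)furan-3-yl]-4-methylpent-3-en-1-yl 3-methylbutanoate, via chloro(furyl)cyclobutenedione 14 (not isolated)
Conditions: 13 (1.0 equiv), Pd2(dba)3 (2.5 mol %), P(2-furyl)3 (10 mol %), THF, 0 °C → rt; then Bu3SnH (1.05 equiv, slow addition), 0 °C
Reagents that add atoms: 3,4-dichlorocyclobut-3-ene-1,2-dione (13), O=C1C(Cl)=C(Cl)C1=O
Why: Stille coupling of the vinylogous acid chloride with the 2-furylstannane (oxidative addition of C–Cl to zerovalent palladium, Sn-to-Pd transmetalation, reductive elimination) should stop at mono-substitution because the furyl donor deactivates the second C–Cl bond, and the same catalyst then mediates tin hydride hydrodechlorination of 14, the palladium-catalysed Bu3SnH reduction known for acid chlorides.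

Step 6
Reactants: 15 (1R)-1-[5-(3,4-dioxocyclobut-1-en-1-yl)furan-3-yl]-4-methylpent-3-en-1-yl 3-methylbutanoate
Product: 17 chloro(dimethylglyoxime)(pyridine)cobalt maleoyl complex of 15 (3-furyl-1-cobaltacyclopent-3-ene-2,5-dione), via bis(triphenylphosphine) maleoylcobalt chloride 16 (not isolated)
Conditions: ClCo(PPh3)3 (1.05 equiv), PhH, rt; then dimethylglyoxime (1.2 equiv), pyridine, rt; precipitation from Et2O/hexane
Reagents that add atoms: chlorotris(triphenylphosphine)cobalt, Cl[Co-3]([P+](c1ccccc1)(c1ccccc1)c1ccccc1)([P+](c1ccccc1)(c1ccccc1)c1ccccc1)[P+](c1ccccc1)(c1ccccc1)c1ccccc1; dimethylglyoxime, CC(=NO)C(C)=NO; pyridine, c1ccncc1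
Why: Oxidative addition of the strained acyl–acyl C1–C2 bond of the cyclobutenedione to univalent cobalt (C–C activation driven by ring strain) should give the trivalent-cobalt maleoyl metallacycle 16, and exchange of both phosphines for dimethylglyoxime and pyridine gives the octahedral complex 17 that is the alkyne-reactive form.

Step 7
Reactants: 17 chloro(dimethylglyoxime)(pyridine)cobalt maleoyl complex; 18 acetylene
Product: 20 (1R)-1-[5-(3,6-dioxocyclohexa-1,4-dien-1-yl)furan-3-yl]-4-methylpent-3-en-1-yl 3-methylbutanoate (CNP0219765.1), via seven-membered cobaltacycle 19 (not isolated)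
Conditions: HC≡CH (1 atm), CoCl2·6H2O (1.0 equiv), ClCH2CH2Cl, 60 °C
Reagents that add atoms: acetylene (18), C#C
Why: Cobalt dichloride as Lewis acid should labilise a ligand of the octahedral trivalent-cobalt complex 17 so that acetylene binds cis to an acyl group and inserts into the less hindered Co–acyl bond (the acyl flanked by C3–H), forming the quinone C4–C5 bond and the seven-membered cobaltacycle 19. C(sp2)–C(acyl) reductive elimination from 19 then forms the C6–C1 bond and releases the quinone, cobalt leaving in the univalent state. The closest known reaction type is the quinone synthesis from maleoylcobalt dimethylglyoxime complexes (made from cyclobutenediones) and alkynes, for which terminal alkynes and aryl-substituted maleoyl complexes are established substrates. The six-membered quinone ring is closed by reductive elimination from a seven-membered metallacycle, a formal [4+2] annulation of the four-carbon maleoyl unit with the two-carbon alkyne and not a polar or radical cyclisation. No stereocenter is formed, and the R center on the furan side chain is remote from the metal and should stay intact. The step needs chemoselectivity for the alkyne over the trisubstituted prenyl alkene and the furan, secured by the far stronger binding and insertion aptitude of an unhindered alkyne, while regioselectivity is no issue because acetylene is symmetric and both insertion senses converge on 20.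

Compound list
1 | furan-3-carbaldehyde | O=Cc1ccoc1 | starting material
2 | lithium (furan-3-yl)(morpholin-4-yl)methanolate (not isolated) | [Li]OC(c1ccoc1)N1CCOCC1 | intermediate
3 | lithium (5-lithiofuran-3-yl)(morpholin-4-yl)methanolate (not isolated) | [Li]OC(N1CCOCC1)c1coc([Li])c1 | intermediate
4 | lithium (morpholin-4-yl)[5-(tributylstannyl)furan-3-yl]methanolate (not isolated) | [Li]OC(N1CCOCC1)c1coc([Sn](CCCC)(CCCC)CCCC)c1 | intermediate
5 | 5-(tributylstannyl)furan-3-carbaldehyde | O=Cc1coc([Sn](CCCC)(CCCC)CCCC)c1 | intermediate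
6 | (+)-B-allyldiisopinocampheylborane (from (−)-α-pinene) | C=CCB([C@H]1C[C@H]2C[C@@H]([C@@H]1C)C2(C)C)[C@H]1C[C@H]2C[C@@H]([C@@H]1C)C2(C)C | starting material
7 | (1R)-1-[5-(tributylstannyl)furan-3-yl]but-3-en-1-yl diisopinocampheylborinate (not isolated) | C=CC[C@@H](OB([C@H]1C[C@H]2C[C@@H]([C@@H]1C)C2(C)C)[C@H]1C[C@H]2C[C@@H]([C@@H]1C)C2(C)C)c1coc([Sn](CCCC)(CCCC)CCCC)c1 | intermediate
8 | (1R)-1-[5-(tributylstannyl)furan-3-yl]but-3-en-1-ol | C=CC[C@@H](O)c1coc([Sn](CCCC)(CCCC)CCCC)c1 | intermediate
9 | 3-methylbutanoyl chloride | CC(C)CC(Cl)=O | starting material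
10 | (1R)-1-[5-(tributylstannyl)furan-3-yl]but-3-en-1-yl 3-methylbutanoate | C=CC[C@@H](OC(=O)CC(C)C)c1coc([Sn](CCCC)(CCCC)CCCC)c1 | intermediate
11 | 2-methylbut-2-ene | CC=C(C)C | starting material
12 | (1R)-4-methyl-1-[5-(tributylstannyl)furan-3-yl]pent-3-en-1-yl 3-methylbutanoate | CC(C)=CC[C@@H](OC(=O)CC(C)C)c1coc([Sn](CCCC)(CCCC)CCCC)c1 | intermediate
13 | 3,4-dichlorocyclobut-3-ene-1,2-dione | O=C1C(Cl)=C(Cl)C1=O | starting material
14 | (1R)-1-[5-(2-chloro-3,4-dioxocyclobut-1-en-1-yl)furan-3-yl]-4-methylpent-3-en-1-yl 3-methylbutanoate (not isolated) | CC(C)=CC[C@@H](OC(=O)CC(C)C)c1coc(C2=C(Cl)C(=O)C2=O)c1 | intermediate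
15 | (1R)-1-[5-(3,4-dioxocyclobut-1-en-1-yl)furan-3-yl]-4-methylpent-3-en-1-yl 3-methylbutanoate | CC(C)=CC[C@@H](OC(=O)CC(C)C)c1coc(C2=CC(=O)C2=O)c1 | intermediate
16 | chlorobis(triphenylphosphine)cobalt maleoyl complex of 15, a 3-furyl-1-cobaltacyclopent-3-ene-2,5-dione (not isolated) | CC(C)=CC[C@@H](OC(=O)CC(C)C)c1coc(C2=CC(=O)[Co-2](Cl)([P+](c3ccccc3)(c3ccccc3)c3ccccc3)([P+](c3ccccc3)(c3ccccc3)c3ccccc3)C2=O)c1 | intermediate
17 | chloro(dimethylglyoxime)(pyridine)cobalt maleoyl complex of 15, a 3-furyl-1-cobaltacyclopent-3-ene-2,5-dione | CC(C)=CC[C@@H](OC(=O)CC(C)C)c1coc(C2=CC(=O)[Co-3]3(Cl)([n+]4ccccc4)([N+](O)=C(C)C(C)=[N+]3O)C2=O)c1 | intermediate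
18 | acetylene | C#C | starting material
19 | chloro(dimethylglyoxime)(pyridine) 3-furyl-1-cobaltacyclohepta-3,6-diene-2,5-dione (not isolated) | CC(C)=CC[C@@H](OC(=O)CC(C)C)c1coc(C2=CC(=O)C=C[Co-3]3(Cl)([n+]4ccccc4)([N+](O)=C(C)C(C)=[N+]3O)C2=O)c1 | intermediate
20 | (1R)-1-[5-(3,6-dioxocyclohexa-1,4-dien-1-yl)furan-3-yl]-4-methylpent-3-en-1-yl 3-methylbutanoate | CC(C)=CC[C@@H](OC(=O)CC(C)C)c1coc(C2=CC(=O)C=CC2=O)c1 | target

Total step count: 7. Longest linear sequence: 7 steps, from furan-3-carbaldehyde (1) to 20.

Steps most likely to fail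

1. Step 7 (key step). What may go wrong: repeated insertion or oligomerisation of acetylene at cobalt, or consumption of the unhindered quinone by the liberated pyridine and oxime ligands. The fallback sets out from 15 and comes back at 20. Chemoselective 1,2-addition of CH2=CHMgBr/CeCl3 (THF, −78 °C) to a ring carbonyl of 15 should give (1R)-1-[5-(4-ethenyl-4-hydroxy-3-oxocyclobut-1-en-1-yl)furan-3-yl]-4-methylpent-3-en-1-yl 3-methylbutanoate F1 as a mixture of carbinol epimers (attack at either carbonyl leads to the same arene). Heating in toluene at 110 °C should open the cyclobutenone to a dienylketene that closes by 6π electrocyclisation and tautomerises to the hydroquinone (1R)-1-[5-(2,5-dihydroxyphenyl)furan-3-yl]-4-methylpent-3-en-1-yl 3-methylbutanoate F2. Oxidation with Ag2O (Et2O, rt) should then give 20.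

2. Step 5. What may go wrong: tin hydride reduction of the ene-dione of 15, coupling at both C–Cl bonds of 13, or hydrolysis of 14 before it is reduced. The fallback sets out from 12 and comes back at 15; the ring hydrogen is installed before the coupling. Commercial diisopropyl squarate is reduced with LiAlH(OtBu)3 (THF, −78 °C) to 4-hydroxy-2,3-di(propan-2-yloxy)cyclobut-2-en-1-one F3, which conc. HCl (cat., CH2Cl2) should convert to 3-(propan-2-yloxy)cyclobut-3-ene-1,2-dione F4. Aqueous HCl hydrolysis should give 3-hydroxycyclobut-3-ene-1,2-dione F5 (semisquaric acid), and (COCl)2 with catalytic DMF should give 3-chlorocyclobut-3-ene-1,2-dione F6. Stille coupling of F6 with 12 (Pd2(dba)3, P(2-furyl)3, THF) should give 15 directly.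

3. Step 6. What may go wrong: conjugate attack of released triphenylphosphine on the unsubstituted ring carbon of 15, or decomposition of the metallacycle during ligand exchange. The fallback sets out from 15 and comes back at 20 by a metal-free ring expansion. HC≡CMgBr/CeCl3 (THF, −78 °C) should add to a ring carbonyl to give (1R)-1-[5-(4-ethynyl-4-hydroxy-3-oxocyclobut-1-en-1-yl)furan-3-yl]-4-methylpent-3-en-1-yl 3-methylbutanoate F7 as a mixture of carbinol epimers. Thermolysis in toluene at 110 °C (Moore rearrangement: ring opening to an enynylketene, cyclisation to a diradical, hydrogen transfer) should give 20 without a separate oxidation.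

Further compounds
F1 | step 7 | (1R)-1-[5-(4-ethenyl-4-hydroxy-3-oxocyclobut-1-en-1-yl)furan-3-yl]-4-methylpent-3-en-1-yl 3-methylbutanoate | CC(C)=CC[C@@H](OC(=O)CC(C)C)c1coc(C2=CC(=O)C2(O)C=C)c1
F2 | step 7 | (1R)-1-[5-(2,5-dihydroxyphenyl)furan-3-yl]-4-methylpent-3-en-1-yl 3-methylbutanoate | CC(C)=CC[C@@H](OC(=O)CC(C)C)c1coc(-c2cc(O)ccc2O)c1
F3 | step 5 | 4-hydroxy-2,3-di(propan-2-yloxy)cyclobut-2-en-1-one | CC(C)OC1=C(OC(C)C)C(=O)C1O
F4 | step 5 | 3-(propan-2-yloxy)cyclobut-3-ene-1,2-dione | CC(C)OC1=CC(=O)C1=O
F5 | step 5 | 3-hydroxycyclobut-3-ene-1,2-dione | OC1=CC(=O)C1=O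
F6 | step 5 | 3-chlorocyclobut-3-ene-1,2-dione | ClC1=CC(=O)C1=O
F7 | step 6 | (1R)-1-[5-(4-ethynyl-4-hydroxy-3-oxocyclobut-1-en-1-yl)furan-3-yl]-4-methylpent-3-en-1-yl 3-methylbutanoate | CC(C)=CC[C@@H](OC(=O)CC(C)C)c1coc(C2=CC(=O)C2(O)C#C)c1
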